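**Remarks.** Germacrane numbering is used for the target and late intermediates: ring carbons C1–C10, lactone carbons C11–C13 (C12 carbonyl, C13 exo-methylene), C14 the acetoxymethyl carbon on C10, C15 the methyl on C4. TBS = tert-butyldimethylsilyl, PMB = 4-methoxybenzyl.
Assumption: the (S,S)-ProPhenol ligand is taken to give the (R)-carbinol in step 6; if the sense of induction is the opposite, the commercial (R,R)-ligand is used with no other change.

## Retrosynthetic overview

1. The C1–C10 oxirane comes last, by epoxidation of the strained trans C1=C10 olefin of a macrocyclic triene. Before it, the C8 ester is made by Mitsunobu inversion with (2S,3S)-epoxyangelic acid, itself from angelic acid by Sharpless epoxidation.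
2. Key disconnection C7–C8. In the α-methylene-γ-butyrolactone (ring O–C6–C7–C11–C12) the carbinol C8 sits on C7 next to C11=C13, so C8(O)–C7–C11=C13 is a homoallylic alcohol. That is the retron of a γ-selective chromium allylation of a C8 aldehyde by a 3-(bromomethyl)butenolide; the step closes the ten-membered carbocycle, unveils C11=C13 and sets C7 and C8 from C6.
3. The butenolide comes from a propargylic alcohol by hydroxyl-directed trans-hydroalumination/iodination and carbonylative lactonisation. C6, the only ring stereocentre made by catalysis, comes from zinc–ProPhenol alkynylation of a (Z)-enal.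
4. The acyclic chain comes from neryl acetate (C1–C6, C15, cis C4=C5) by oxidative cleavage and Still–Gennari olefination (C1=C10 with the C14 and C9–C8 arms).
5. Order of ring formation: butenolide, ten-membered ring (key step), C1–C10 oxirane.

Key step: step 15

## Route

Step 1
Reactants: 1 neryl acetate
Product: 3 (2Z)-3-methyl-6-oxohex-2-en-1-yl acetate, via 6,7-epoxyneryl acetate 2 (not isolated)
Conditions: mCPBA (1.05 equiv), CH2Cl2, −20 to 0 °C; then H5IO6, THF/H2O, 0 °C
Reagents that add atoms: mCPBA, OOC(=O)c1cccc(Cl)c1; water, O (the aldehyde oxygen stems from the epoxide oxygen or from water)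
Why: The remote trisubstituted olefin is more electron-rich than the one deactivated by the allylic acetate, so peracid epoxidation is regioselective, and periodic acid cleaves the epoxide through its diol to the aldehyde (epoxidation, then oxidative glycol cleavage) without touching the Z-olefin.

Step 2
Reactants: 4 methyl 2-[bis(2,2,2-trifluoroethoxy)phosphoryl]acetate; 5 tert-butyl(2-iodoethoxy)dimethylsilane
Product: 6 methyl 2-[bis(2,2,2-trifluoroethoxy)phosphoryl]-4-(TBS-oxy)butanoate (racemic)
Conditions: NaH, DMSO/THF, 0 °C to rt (slight excess of 4)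
Reagents that add atoms: none
Why: C-alkylation of the stabilised phosphonoacetate anion by a primary iodide (phosphonate alkylation); the new stereocentre is lost again in step 3.

Step 3
Reactants: 3 (2Z)-3-methyl-6-oxohex-2-en-1-yl acetate; 6 phosphonate
Product: 7 methyl (2Z,6Z)-8-acetoxy-2-[2-(TBS-oxy)ethyl]-6-methylocta-2,6-dienoate
Conditions: KN(SiMe3)2, 18-crown-6, THF, −78 °C; then 3
Reagents that add atoms: none
Why: Still–Gennari olefination, in which the electron-poor bis(trifluoroethyl) phosphonate under dissociating conditions eliminates kinetically to the (Z)-enoate, so the ester carbon (later C14) ends up cis to the chain (C2) and the silyloxyethyl arm (C9–C8) trans to it.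

Step 4
Reactants: 7 acetoxy enoate
Product: 8 methyl (2Z,6Z)-2-[2-(TBS-oxy)ethyl]-8-hydroxy-6-methylocta-2,6-dienoate
Conditions: K2CO3 (0.2 equiv), MeOH, 0 °C to rt
Reagents that add atoms: none
Why: Base-catalysed transesterification removes the primary allylic acetate, while the methyl ester is degenerate toward methoxide and the silyl ether is stable.

Step 5
Reactants: 8 allylic alcohol
Product: 9 methyl (2Z,6Z)-2-[2-(TBS-oxy)ethyl]-6-methyl-8-oxoocta-2,6-dienoate
Conditions: MnO2, CH2Cl2, rt
Reagents that add atoms: none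
Why: Heterogeneous, neutral allylic oxidation with MnO2 stops at the enal and keeps the Z geometry of the neral-type olefin.

Step 6
Reactants: 9 (Z)-enal; 10 4-methoxybenzyl propargyl ether
Product: 11 methyl (2Z,6Z,8R)-2-[2-(TBS-oxy)ethyl]-8-hydroxy-11-(PMB-oxy)-6-methylundeca-2,6-dien-9-ynoate
Conditions: Me2Zn (3 equiv), (S,S)-ProPhenol (20 mol %), Ph3P=O (40 mol %), toluene, 0 °C to rt
Reagents that add atoms: none
Why: Dinuclear zinc–ProPhenol-catalysed asymmetric alkynylation of an α,β-unsaturated aldehyde, in which the chiral dizinc pocket delivers the alkynylzinc to one face of the enal and so sets C6 (C8 of this chain, R) by catalyst control; the conjugated ester is inert to alkynylzinc.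

Step 7
Reactants: 11 hydroxy ynoate
Product: 12 (2Z,6Z,8R)-2-[2-(TBS-oxy)ethyl]-11-(PMB-oxy)-6-methylundeca-2,6-dien-9-yne-1,8-diol
Conditions: i-Bu2AlH (4 equiv), CH2Cl2, −78 °C; aq. potassium sodium tartrate work-up
Reagents that add atoms: none
Why: 1,2-Reduction of the conjugated methyl ester to the allylic alcohol by i-Bu2AlH at −78 °C, where the alkyne, the ethers and the carbinol stereocentre are untouched.

Step 8
Reactants: 12 propargylic diol
Product: 14 (2Z,6Z,8R,9Z)-2-[2-(TBS-oxy)ethyl]-10-iodo-11-(PMB-oxy)-6-methylundeca-2,6,9-triene-1,8-diol, via cyclic alkenylaluminate 13 (not isolated)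
Conditions: NaAlH2(OCH2CH2OMe)2 (3 equiv), THF, 0 °C to rt; then I2, THF, −78 °C
Reagents that add atoms: iodine, II
Why: Hydroxyl-directed trans-hydroalumination of a propargylic alcohol, in which the C6 alkoxide delivers hydride to C7 and holds aluminium on C11 in a five-membered alkoxyaluminate; iodinolysis with retention gives the (Z)-iodide with iodine cis to C6.

Step 9
Reactants: 14 (Z)-iodo diol
Product: 15 (5R)-5-[(1Z,5Z)-8-(TBS-oxy)-6-(hydroxymethyl)-2-methylocta-1,5-dien-1-yl]-3-[(PMB-oxy)methyl]furan-2(5H)-one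
Conditions: PdCl2(PPh3)2 (5 mol %), CO (1 atm), K2CO3, THF, rt
Reagents that add atoms: carbon monoxide, [C-]#[O+]
Why: Palladium-catalysed carbonylative lactonisation (oxidative addition into the vinyl C–I bond, CO insertion, capture of the acylpalladium by the cis C6 hydroxyl) closes the butenolide with C12 on C11; C6 is not involved, and the C14 hydroxyl is still unacylated, so no allylic ester is exposed to zerovalent palladium.

Step 10
Reactants: 15 hydroxy butenolide
Product: 16 (5R)-5-[(1Z,5Z)-6-(acetoxymethyl)-8-(TBS-oxy)-2-methylocta-1,5-dien-1-yl]-3-[(PMB-oxy)methyl]furan-2(5H)-one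
Conditions: Ac2O, pyridine, CH2Cl2, 0 °C
Reagents that add atoms: acetic anhydride, CC(=O)OC(C)=O
Why: Acetylation of the only free hydroxyl installs the C14 acetate of the target; pyridine is too weak a base to deprotonate the γ-position (C6) of the butenolide.

Step 11
Reactants: 16 PMB ether
Product: 17 (5R)-5-[(1Z,5Z)-6-(acetoxymethyl)-8-(TBS-oxy)-2-methylocta-1,5-dien-1-yl]-3-(hydroxymethyl)furan-2(5H)-one
Conditions: DDQ, CH2Cl2/aq. NaH2PO4–Na2HPO4 buffer (pH 7), 0 °C
Reagents that add atoms: none
Why: Oxidative cleavage of the PMB ether by DDQ (benzylic hydride abstraction, hydrolysis of the oxocarbenium ion) under buffered conditions leaves silyl ether, acetate and olefins intact.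

Step 12
Reactants: 17 allylic alcohol
Product: 18 (5R)-5-[(1Z,5Z)-6-(acetoxymethyl)-8-(TBS-oxy)-2-methylocta-1,5-dien-1-yl]-3-(bromomethyl)furan-2(5H)-one
Conditions: CBr4, PPh3, CH2Cl2, 0 °C
Reagents that add atoms: carbon tetrabromide, BrC(Br)(Br)Br
Why: Appel bromination (SN2 of bromide on the alkoxyphosphonium ion) converts the primary allylic alcohol to the bromide under neutral conditions that cannot epimerise C6.

Step 13
Reactants: 18 silyl ether
Product: 19 (5R)-5-[(1Z,5Z)-6-(acetoxymethyl)-8-hydroxy-2-methylocta-1,5-dien-1-yl]-3-(bromomethyl)furan-2(5H)-one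
Conditions: aq. HF (48%), MeCN, 0 °C
Reagents that add atoms: none
Why: Acidic fluoride cleaves the primary TBS ether without any base or nucleophile that could attack the allylic bromide or deprotonate C6.

Step 14
Reactants: 19 primary alcohol
Product: 20 (5R)-5-[(1Z,5Z)-6-(acetoxymethyl)-2-methyl-8-oxoocta-1,5-dien-1-yl]-3-(bromomethyl)furan-2(5H)-one
Conditions: Dess–Martin periodinane, NaHCO3, CH2Cl2, 0 °C; used crude
Reagents that add atoms: none
Why: Dess–Martin oxidation under buffered, non-basic conditions gives the β,γ-unsaturated aldehyde without conjugation of the C1=C10 olefin.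

Step 15
Reactants: 20 bromobutenolide aldehyde
Product: 22 (6R,7R,8S)-14-acetoxy-8-hydroxygermacra-1(10),4,11(13)-trien-6,12-olide, via allylchromium dichloride 21 (not isolated)
Conditions: CrCl2 (10 equiv), 4 Å molecular sieves, THF, rt, syringe-pump addition of 20 (final 2 mM)
Reagents that add atoms: none
Why: Two equivalents of CrCl2 reduce the allylic C13–Br bond to the allylchromium dichloride 21, which adds to the tethered aldehyde through its γ-carbon C7 in a six-membered chair transition state (Cr–O=C8···C7=C11–C13), so the double bond moves to C11=C13 and the α-methylene lactone is unveiled as the C–C bond forms. The closest known reaction type is the Nozaki–Hiyama–Kishi (chromium Barbier) allylation of aldehydes by 3-(bromomethyl)furan-2(5H)-ones, here in its macrocyclising form as used for ten-membered carbocycles. The ten-membered carbocycle closes by 10-exo-trig attack of C7 on the aldehyde carbon C8 (SE2′ at the allyl unit), and the butenolide becomes the trans-fused five-membered ring. C7 is controlled by C6: the C5 side chain blocks one face of the planar butenolide and C8 bonds to the other, which gives the 6,7-trans lactone (7R). C8 is controlled by the chair, in which the ring bond C8–C9 is equatorial and anti to C11, so the 8S (8α) alcohol is expected; step 19 is built on this outcome and inverts it. The step needs γ- over α-attack (inherent to allylchromium reagents; α-attack would give a twelve-membered ring), ring closure over oligomerisation (slow addition, with the cis C4=C5 olefin and the butenolide pre-bending the chain) and an unconjugated aldehyde (neutral aprotic medium, aldehyde consumed as it is added); acetate, lactone and olefins are inert to CrCl2.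

Step 16
Reactants: 23 angelic acid
Product: 24 (2Z)-2-methylbut-2-en-1-ol
Conditions: LiAlH4, Et2O, 0 °C
Reagents that add atoms: none
Why: Hydride reduction of the carboxylic acid to the allylic alcohol, which leaves the Z-olefin geometry unchanged.

Step 17
Reactants: 24 (2Z)-2-methylbut-2-en-1-ol
Product: 25 [(2R,3S)-2,3-dimethyloxiran-2-yl]methanol
Conditions: Ti(OiPr)4 (10 mol %), D-(−)-diethyl tartrate (12 mol %), t-BuOOH, 4 Å molecular sieves, CH2Cl2, −20 °C
Reagents that add atoms: tert-butyl hydroperoxide, CC(C)(C)OO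
Why: Sharpless asymmetric epoxidation, in which the D-(−)-tartrate titanium complex delivers oxygen to the olefin face that gives the (2R,3S)-epoxide, the trans relation of the two methyl groups coming from the Z-olefin.

Step 18
Reactants: 25 epoxy alcohol
Product: 26 (2S,3S)-2,3-dimethyloxirane-2-carboxylic acid
Conditions: RuCl3 (2 mol %), NaIO4, MeCN/EtOAc/H2O, rt
Reagents that add atoms: water, O
Why: Ruthenium tetroxide-catalysed oxidation of the primary alcohol through the aldehyde hydrate to the glycidic acid leaves both oxirane centres untouched (the descriptor at C2 changes from R to S only through the priority change).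

Step 19
Reactants: 22 (8S)-alcohol; 26 (2S,3S)-epoxy acid
Product: 27 (6R,7R,8R)-14-acetoxy-8-[(2S,3S)-2,3-dimethyloxirane-2-carbonyloxy]germacra-1(10),4,11(13)-trien-6,12-olide
Conditions: PPh3, DIAD, toluene, 0 °C to rt
Reagents that add atoms: none
Why: Mitsunobu esterification, in which the C8 alkoxyphosphonium ion is displaced by the carboxylate of the fairly acidic glycidic acid in an SN2 step, so acylation and inversion 8S to 8R occur in one operation.

Step 20
Reactants: 27 triene ester
Product: 28 target, (1R,6R,7R,8R,10S)-14-acetoxy-1,10-epoxy-8-[(2S,3S)-2,3-dimethyloxirane-2-carbonyloxy]germacra-4,11(13)-dien-6,12-olide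
Conditions: dimethyldioxirane (1.1 equiv), acetone, −20 °C
Reagents that add atoms: dimethyldioxirane, CC1(C)OO1
Why: Electrophilic epoxidation should pick the strained trans C1=C10 olefin over the cis C4=C5 olefin and the electron-poor exo-methylene, and attack its outer face in the ring conformer that holds C14 on the side of H6 and the C8 ester, which gives 1R,10S; the neutral reagent avoids acid-promoted transannular cyclisation.

## Compound list

1 | neryl acetate, (2Z)-3,7-dimethylocta-2,6-dien-1-yl acetate | CC(=O)OC/C=C(/C)CCC=C(C)C | starting material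
2 | 6,7-epoxyneryl acetate, (2Z)-5-(3,3-dimethyloxiran-2-yl)-3-methylpent-2-en-1-yl acetate (racemic) | CC(=O)OC/C=C(/C)CCC1OC1(C)C | intermediate
3 | (2Z)-3-methyl-6-oxohex-2-en-1-yl acetate | CC(=O)OC/C=C(/C)CCC=O | intermediate
4 | methyl 2-[bis(2,2,2-trifluoroethoxy)phosphoryl]acetate | COC(=O)CP(=O)(OCC(F)(F)F)OCC(F)(F)F | starting material
5 | tert-butyl(2-iodoethoxy)dimethylsilane | CC(C)(C)[Si](C)(C)OCCI | starting material
6 | methyl 2-[bis(2,2,2-trifluoroethoxy)phosphoryl]-4-[(tert-butyldimethylsilyl)oxy]butanoate (racemic) | COC(=O)C(CCO[Si](C)(C)C(C)(C)C)P(=O)(OCC(F)(F)F)OCC(F)(F)F | intermediate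
7 | methyl (2Z,6Z)-8-acetoxy-2-{2-[(tert-butyldimethylsilyl)oxy]ethyl}-6-methylocta-2,6-dienoate | CC(=O)OC/C=C(/C)CC/C=C(\C(=O)OC)CCO[Si](C)(C)C(C)(C)C | intermediate
8 | methyl (2Z,6Z)-2-{2-[(tert-butyldimethylsilyl)oxy]ethyl}-8-hydroxy-6-methylocta-2,6-dienoate | OC/C=C(/C)CC/C=C(\C(=O)OC)CCO[Si](C)(C)C(C)(C)C | intermediate
9 | methyl (2Z,6Z)-2-{2-[(tert-butyldimethylsilyl)oxy]ethyl}-6-methyl-8-oxoocta-2,6-dienoate | O=C/C=C(/C)CC/C=C(\C(=O)OC)CCO[Si](C)(C)C(C)(C)C | intermediate
10 | 4-methoxybenzyl propargyl ether, 1-methoxy-4-[(prop-2-yn-1-yloxy)methyl]benzene | C#CCOCc1ccc(OC)cc1 | starting material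
11 | methyl (2Z,6Z,8R)-2-{2-[(tert-butyldimethylsilyl)oxy]ethyl}-8-hydroxy-11-[(4-methoxybenzyl)oxy]-6-methylundeca-2,6-dien-9-ynoate | O[C@@H](C#CCOCc1ccc(OC)cc1)/C=C(/C)CC/C=C(\C(=O)OC)CCO[Si](C)(C)C(C)(C)C | intermediate
12 | (2Z,6Z,8R)-2-{2-[(tert-butyldimethylsilyl)oxy]ethyl}-11-[(4-methoxybenzyl)oxy]-6-methylundeca-2,6-dien-9-yne-1,8-diol | O[C@@H](C#CCOCc1ccc(OC)cc1)/C=C(/C)CC/C=C(\CO)CCO[Si](C)(C)C(C)(C)C | intermediate
13 | cyclic sodium alkenylaluminate of 12 (2,2-bis(2-methoxyethoxy)-2,5-dihydro-1,2-oxaluminol-2-uide, aluminium on C11, C14 as sodium alkoxide) | [Na+].[Na+].COCCO[Al-]1(OCCOC)O[C@H](/C=C(/C)CC/C=C(\C[O-])CCO[Si](C)(C)C(C)(C)C)C=C1COCc1ccc(OC)cc1 | intermediate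
14 | (2Z,6Z,8R,9Z)-2-{2-[(tert-butyldimethylsilyl)oxy]ethyl}-10-iodo-11-[(4-methoxybenzyl)oxy]-6-methylundeca-2,6,9-triene-1,8-diol | O[C@@H](/C=C(\I)COCc1ccc(OC)cc1)/C=C(/C)CC/C=C(\CO)CCO[Si](C)(C)C(C)(C)C | intermediate
15 | (5R)-5-[(1Z,5Z)-8-[(tert-butyldimethylsilyl)oxy]-6-(hydroxymethyl)-2-methylocta-1,5-dien-1-yl]-3-{[(4-methoxybenzyl)oxy]methyl}furan-2(5H)-one | O=C1O[C@H](/C=C(/C)CC/C=C(\CO)CCO[Si](C)(C)C(C)(C)C)C=C1COCc1ccc(OC)cc1 | intermediate
16 | (5R)-5-[(1Z,5Z)-6-(acetoxymethyl)-8-[(tert-butyldimethylsilyl)oxy]-2-methylocta-1,5-dien-1-yl]-3-{[(4-methoxybenzyl)oxy]methyl}furan-2(5H)-one | O=C1O[C@H](/C=C(/C)CC/C=C(\COC(C)=O)CCO[Si](C)(C)C(C)(C)C)C=C1COCc1ccc(OC)cc1 | intermediate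
17 | (5R)-5-[(1Z,5Z)-6-(acetoxymethyl)-8-[(tert-butyldimethylsilyl)oxy]-2-methylocta-1,5-dien-1-yl]-3-(hydroxymethyl)furan-2(5H)-one | O=C1O[C@H](/C=C(/C)CC/C=C(\COC(C)=O)CCO[Si](C)(C)C(C)(C)C)C=C1CO | intermediate
18 | (5R)-5-[(1Z,5Z)-6-(acetoxymethyl)-8-[(tert-butyldimethylsilyl)oxy]-2-methylocta-1,5-dien-1-yl]-3-(bromomethyl)furan-2(5H)-one | O=C1O[C@H](/C=C(/C)CC/C=C(\COC(C)=O)CCO[Si](C)(C)C(C)(C)C)C=C1CBr | intermediate
19 | (5R)-5-[(1Z,5Z)-6-(acetoxymethyl)-8-hydroxy-2-methylocta-1,5-dien-1-yl]-3-(bromomethyl)furan-2(5H)-one | O=C1O[C@H](/C=C(/C)CC/C=C(\COC(C)=O)CCO)C=C1CBr | intermediate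
20 | (5R)-5-[(1Z,5Z)-6-(acetoxymethyl)-2-methyl-8-oxoocta-1,5-dien-1-yl]-3-(bromomethyl)furan-2(5H)-one | O=C1O[C@H](/C=C(/C)CC/C=C(\COC(C)=O)CC=O)C=C1CBr | intermediate
21 | allylchromium dichloride from 20 (CrCl2 group on C13) | O=C1O[C@H](/C=C(/C)CC/C=C(\COC(C)=O)CC=O)C=C1C[Cr](Cl)Cl | intermediate
22 | (6R,7R,8S)-14-acetoxy-8-hydroxygermacra-1(10),4,11(13)-trien-6,12-olide (C1=C10 trans in the ring with C14 cis to C2, C4=C5 cis in the ring, trans-fused lactone) | C=C1C(=O)O[C@@H]2/C=C(/C)CC/C=C(\COC(C)=O)C[C@H](O)[C@@H]12 | intermediate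
23 | angelic acid, (2Z)-2-methylbut-2-enoic acid | C/C=C(/C)C(=O)O | starting material
24 | (2Z)-2-methylbut-2-en-1-ol | C/C=C(/C)CO | intermediate
25 | [(2R,3S)-2,3-dimethyloxiran-2-yl]methanol | OC[C@@]1(C)O[C@H]1C | intermediate
26 | (2S,3S)-2,3-dimethyloxirane-2-carboxylic acid ((2S,3S)-epoxyangelic acid) | OC(=O)[C@@]1(C)O[C@H]1C | intermediate
27 | (6R,7R,8R)-14-acetoxy-8-{[(2S,3S)-2,3-dimethyloxirane-2-carbonyl]oxy}germacra-1(10),4,11(13)-trien-6,12-olide | C=C1C(=O)O[C@@H]2/C=C(/C)CC/C=C(\COC(C)=O)C[C@@H](OC(=O)[C@@]3(C)O[C@H]3C)[C@@H]12 | intermediate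
28 | (1R,6R,7R,8R,10S)-14-acetoxy-1,10-epoxy-8-{[(2S,3S)-2,3-dimethyloxirane-2-carbonyl]oxy}germacra-4,11(13)-dien-6,12-olide (C4=C5 cis in the ring) | C=C1C(=O)O[C@@H]2/C=C(/C)CC[C@H]3O[C@]3(COC(C)=O)C[C@@H](OC(=O)[C@@]3(C)O[C@H]3C)[C@@H]12 | target

## Step count and risks

Total step count: 20. Longest linear sequence: 16 (steps 1, 3–15, 19, 20); step 2 and steps 16–18 are side branches.

**Step 15 (macrocyclisation).** The ring closure may lose to intermolecular allylation (oligomers), the β,γ-unsaturated aldehyde may slip into conjugation during the slow addition, or the allylchromium species may be protonated before it cyclises. The fallback replaces the transient allylchromium by an isolable allylstannane and closes the ring in an open, Lewis-acid-promoted SE2′ step. It sets out from alcohol 19, which with (Bu3Sn)2 and catalytic Pd(PPh3)4 in THF at rt (the allylic bromide ionises far faster than the C14 allylic acetate) should give (5R)-5-[(1Z,5Z)-6-(acetoxymethyl)-8-hydroxy-2-methylocta-1,5-dien-1-yl]-3-[(tributylstannyl)methyl]furan-2(5H)-one F1. Buffered Dess–Martin oxidation should give the corresponding stannyl aldehyde F2. BF3·OEt2 in CH2Cl2 at −78 °C under high dilution should then add C7 to the activated aldehyde, with the ring bond C8–C9 again anti to C11, and the fallback comes back to the route at alcohol 22.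

**Step 19 (Mitsunobu inversion).** Displacement at the hindered ring carbon C8 by an α-quaternary carboxylate may be slow, so that elimination toward C9 or recovery of the alcohol takes over. The fallback separates activation from displacement. It sets out from 22, which with ClCH2SO2Cl and pyridine in CH2Cl2 at 0 °C should give the (8S)-chloromethanesulfonate of 22 F3. Heating F3 with the caesium salt of acid 26 (from 26 and Cs2CO3) and 18-crown-6 in toluene at 60 °C should displace the sulfonate with inversion, and the fallback comes back to the route at ester 27.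

**Step 20 (final epoxidation).** The oxidant may not discriminate enough between the C1=C10 and C4=C5 olefins or between the two faces of C1=C10, and the new oxirane may undergo transannular opening. The fallback changes from undirected substrate control to a hydroxyl-directed, reagent-controlled epoxidation. It sets out from 27: a lipase (Candida antarctica lipase B, aq. NaH2PO4–Na2HPO4 buffer pH 7/acetone, rt) should remove only the unhindered primary C14 acetate to give (6R,7R,8R)-8-{[(2S,3S)-2,3-dimethyloxirane-2-carbonyl]oxy}-14-hydroxygermacra-1(10),4,11(13)-trien-6,12-olide F4. Sharpless epoxidation with Ti(OiPr)4, L-(+)-diethyl tartrate and t-BuOOH in CH2Cl2 at −20 °C acts only on the allylic-alcohol olefin, with the tartrate chosen for 1R,10S, and should give the (1R,10S)-1,10-epoxy-14-hydroxy compound F5. Acetylation (Ac2O, pyridine, 0 °C) brings the fallback back to the route at target 28.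

## Further compounds

F1 | step 15 | (5R)-5-[(1Z,5Z)-6-(acetoxymethyl)-8-hydroxy-2-methylocta-1,5-dien-1-yl]-3-[(tributylstannyl)methyl]furan-2(5H)-one | O=C1O[C@H](/C=C(/C)CC/C=C(\COC(C)=O)CCO)C=C1C[Sn](CCCC)(CCCC)CCCC
F2 | step 15 | (5R)-5-[(1Z,5Z)-6-(acetoxymethyl)-2-methyl-8-oxoocta-1,5-dien-1-yl]-3-[(tributylstannyl)methyl]furan-2(5H)-one | O=C1O[C@H](/C=C(/C)CC/C=C(\COC(C)=O)CC=O)C=C1C[Sn](CCCC)(CCCC)CCCC
F3 | step 19 | (6R,7S,8S)-14-acetoxy-8-[(chloromethanesulfonyl)oxy]germacra-1(10),4,11(13)-trien-6,12-olide | C=C1C(=O)O[C@@H]2/C=C(/C)CC/C=C(\COC(C)=O)C[C@H](OS(=O)(=O)CCl)[C@@H]12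
F4 | step 20 | (6R,7R,8R)-8-{[(2S,3S)-2,3-dimethyloxirane-2-carbonyl]oxy}-14-hydroxygermacra-1(10),4,11(13)-trien-6,12-olide | C=C1C(=O)O[C@@H]2/C=C(/C)CC/C=C(\CO)C[C@@H](OC(=O)[C@@]3(C)O[C@H]3C)[C@@H]12
F5 | step 20 | (1R,6R,7R,8R,10S)-1,10-epoxy-8-{[(2S,3S)-2,3-dimethyloxirane-2-carbonyl]oxy}-14-hydroxygermacra-4,11(13)-dien-6,12-olide | C=C1C(=O)O[C@@H]2/C=C(/C)CC[C@H]3O[C@]3(CO)C[C@@H](OC(=O)[C@@]3(C)O[C@H]3C)[C@@H]12
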